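## Retrosynthetic overview

1. The side chain comes last: a C12 Grignard reagent adds anti across propargyl alcohol (C12–C13), CO2 is captured at C14 and the alkoxide is acetylated, which fixes the 13Z geometry.
2. C8=C17 comes from a Peterson elimination, C2–OMe from α-face hydroboration of a Δ2 alkene, and ring A (formed second) from ring-closing metathesis between an allyl group on C10 and a 1,1-dimethylallyl group on C5.
3. Ring B (formed first) is built as a cyclopentanone and enlarged: a β-oxido carbenoid 1,2-shift inserts C9 between C8 and the quaternary C10 and delivers the C8/C9 enolate, which is hydroxyethylated (C11–C12).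
4. The cyclopentanone comes from 2-methylcyclopent-2-en-1-one by enantioselective conjugate reverse prenylation (C4–C5) and anti allylation (C10); these set C5 and C10.

Assumption: the SMILES is read as the ent-labdane 16-acetoxy-2-methoxy-labda-8(17),13Z-dien-15-oic acid with (2R,5R,9R,10R) configuration (trans-decalin, C2–OMe and C9 side chain equatorial); C1–C20 below are labdane position labels.

## Route

Step 1
Reactants: 1 1-chloro-3-methylbut-2-ene (prenyl chloride)
Product: 3 trimethyl(3-methylbut-2-en-1-yl)silane, via prenylmagnesium chloride 2 (not isolated)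
Conditions: Mg, Me3SiCl, THF, 0 °C to rt; distillation
Reagents that add atoms: chlorotrimethylsilane, C[Si](C)(C)Cl
Why: Barbier-type Grignard silylation, in which the allylic Grignard reagent formed in the presence of Me3SiCl is silylated at its unhindered primary terminus.

Step 2
Reactants: 4 2-methylcyclopent-2-en-1-one; 3 trimethyl(3-methylbut-2-en-1-yl)silane; 5 allyl bromide
Product: 8 (2R,3R)-2-allyl-2-methyl-3-(2-methylbut-3-en-2-yl)cyclopentan-1-one, via silyl enol ether 6 (not isolated), via lithium enolate 7 (not isolated)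
Conditions: confined chiral imidodiphosphorimidate (IDPi) Brønsted acid (2 mol%), toluene, −60 °C; then MeLi, THF, 0 °C; then allyl bromide, DMPU, −78 to 0 °C
Reagents that add atoms: none
Why: Proposed new method: the acid is silylated by 3 to a silylium/chiral-anion pair that O-silylates the enone, the allylsilane then attacks the Si face of the β-carbon (C5) through its γ-carbon (anti SE2′, giving the C4 quaternary centre and the C4–C5 bond) and the β-silyl cation returns Me3Si+ to regenerate the catalyst and give the regiodefined silyl enol ether, after which MeLi releases the lithium enolate and allyl bromide enters anti to the bulky C5 group to set C10; the closest known reactions are the Hosomi–Sakurai conjugate allylation (achiral Lewis acids) and silylium/IDPi asymmetric Mukaiyama–Michael catalysis, but an enantioselective conjugate reverse prenylation of an α-substituted cyclic enone has not been shown.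

Step 3
Reactants: 8 (2R,3R)-2-allyl-2-methyl-3-(2-methylbut-3-en-2-yl)cyclopentan-1-one; 9 dibromomethane; 10 oxirane
Product: 15 (2S,3R,4R)-3-allyl-2-(2-hydroxyethyl)-3-methyl-4-(2-methylbut-3-en-2-yl)cyclohexan-1-one, via dibromomethyllithium 11 (not isolated), via dibromomethyl alkoxide adduct 12 (not isolated), via β-oxido carbenoid 13 (not isolated), via ring-expanded lithium enolate 14 (not isolated)
Conditions: CH2Br2, lithium 2,2,6,6-tetramethylpiperidide (LiTMP), THF, −90 °C, then 8; n-BuLi, −90 to −20 °C; oxirane, LiClO4, −20 °C to rt; H2O; then K2CO3, MeOH, rt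
Reagents that add atoms: none
Why: β-oxido carbenoid ring enlargement of the Nozaki–Yamamoto type, in which bromine–lithium exchange on the LiCHBr2 adduct gives a carbenoid that receives the more substituted quaternary ring carbon in a non-pericyclic 1,2-shift (retention at C10), inserting C9 between C8 and C10 and releasing the C8/C9 enolate regiospecifically; LiClO4-assisted opening of oxirane attaches C11–C12 at C9, and base equilibration through the enol places that chain equatorial, trans to the C10 allyl group.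

Step 4
Reactants: 15 (2S,3R,4R)-3-allyl-2-(2-hydroxyethyl)-3-methyl-4-(2-methylbut-3-en-2-yl)cyclohexan-1-one
Product: 16 (2S,3R,4R)-3-allyl-2-(2-chloroethyl)-3-methyl-4-(2-methylbut-3-en-2-yl)cyclohexan-1-one
Conditions: PPh3, CCl4, CH2Cl2, 0 °C to rt
Reagents that add atoms: carbon tetrachloride, ClC(Cl)(Cl)Cl
Why: Appel reaction of the primary alcohol (SN2 by chloride on the alkoxyphosphonium ion) under neutral conditions that leave the ketone, the alkenes and the stereocentres untouched.

Step 5
Reactants: 16 (2S,3R,4R)-3-allyl-2-(2-chloroethyl)-3-methyl-4-(2-methylbut-3-en-2-yl)cyclohexan-1-one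
Product: 17 (1S,4aR,8aR)-1-(2-chloroethyl)-5,5,8a-trimethyl-3,4,4a,5,8,8a-hexahydronaphthalen-2(1H)-one
Conditions: second-generation Grubbs catalyst (H2IMes)(PCy3)Cl2Ru=CHPh (3 mol%), CH2Cl2, 40 °C
Reagents that add atoms: none
Why: Ring-closing metathesis of the two monosubstituted alkenes, held trans-diequatorial on C5 and C10 and helped by the gem-dimethyl group, closes ring A as an unstrained trans-fused Δ2-octalin with loss of ethene.

Step 6
Reactants: 17 (1S,4aR,8aR)-1-(2-chloroethyl)-5,5,8a-trimethyl-3,4,4a,5,8,8a-hexahydronaphthalen-2(1H)-one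
Product: 18 (1S,2R,4aR,8aR)-1-(2-chloroethyl)-5,5,8a-trimethyl-2-[(trimethylsilyl)methyl]-1,2,3,4,4a,5,8,8a-octahydronaphthalen-2-ol
Conditions: Me3SiCH2Li, CeCl3, THF, −78 °C; H2O quench at −78 °C
Reagents that add atoms: (trimethylsilyl)methyllithium, [Li]C[Si](C)(C)C
Why: Organocerium 1,2-addition (first half of a Peterson olefination) to the hindered, enolisable ketone from the equatorial side away from the axial C10 methyl group; the C8 configuration is inconsequential, and the adduct masks C8 as a β-hydroxysilane so that no ketone or exocyclic alkene competes in the hydroboration.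

Step 7
Reactants: 18 (1S,2R,4aR,8aR)-1-(2-chloroethyl)-5,5,8a-trimethyl-2-[(trimethylsilyl)methyl]-1,2,3,4,4a,5,8,8a-octahydronaphthalen-2-ol
Product: 20 (1S,2R,4aR,7R,8aR)-1-(2-chloroethyl)-5,5,8a-trimethyl-2-[(trimethylsilyl)methyl]decahydronaphthalene-2,7-diol, via alkylborane 19 (not isolated)
Conditions: 9-BBN (3 equiv), THF, 65 °C; then 30% H2O2, aq. NaOAc, 0 °C to rt
Reagents that add atoms: hydrogen peroxide, OO
Why: Hydroboration–oxidation, in which boron adds to C2 (away from the neopentyl C3) from the α face opposite the axial C10 and C4 methyl groups and oxidation with retention gives the equatorial C2 hydroxyl trans to the C10 methyl (2R).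

Step 8
Reactants: 20 (1S,2R,4aR,7R,8aR)-1-(2-chloroethyl)-5,5,8a-trimethyl-2-[(trimethylsilyl)methyl]decahydronaphthalene-2,7-diol
Product: 23 (1R,4aR,7R,8aR)-1-(2-chloroethyl)-7-methoxy-5,5,8a-trimethyl-2-methylidenedecahydronaphthalene, via dipotassium dialkoxide 21 (not isolated), via potassium alkoxide 22 (not isolated)
Conditions: KH, THF, 0 °C to rt; then MeI, 0 °C to rt
Reagents that add atoms: iodomethane, CI
Why: Base-induced Peterson syn-elimination of the tertiary potassium β-silyl alkoxide gives only the exocyclic C8=C17 alkene (faster than attack of that alkoxide on the primary chloride), and the remaining C2 alkoxide is methylated by Williamson etherification without touching any stereocentre.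

Step 9
Reactants: 23 (1R,4aR,7R,8aR)-1-(2-chloroethyl)-7-methoxy-5,5,8a-trimethyl-2-methylidenedecahydronaphthalene; 24 prop-2-yn-1-ol
Product: 29 (2Z)-3-[(acetyloxy)methyl]-5-[(1R,4aR,7R,8aR)-7-methoxy-5,5,8a-trimethyl-2-methylidenedecahydronaphthalen-1-yl]pent-2-enoic acid, via Grignard reagent 25 (not isolated), via chloromagnesium propargyl alkoxide 26 (not isolated), via alkenylmagnesium chelate 27 (not isolated), via magnesium carboxylate 28 (not isolated)
Conditions: Mg, THF, 60 °C; separately 24, i-PrMgCl, THF, −20 °C; combine, CuI (10 mol%), Et2O–THF, 0 °C to rt; CO2 (1 atm), 0 °C; Ac2O, 0 °C; cold 1 M HCl to pH 3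
Reagents that add atoms: carbon dioxide, O=C=O; acetic anhydride, CC(=O)OC(C)=O
Why: Copper-catalysed anti-carbomagnesiation of the propargyl alkoxide (Duboudin type) puts the alkyl group on the internal alkyne carbon and magnesium on the terminal carbon cis to CH2O in a five-membered chelate, so carboxylation gives the 13Z acid skeleton, and the alkoxide is acetylated before acidification so that no free hydroxy acid is present to lactonise.

## Compound list

1 | 1-chloro-3-methylbut-2-ene (prenyl chloride) | CC(C)=CCCl | starting material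
2 | (3-methylbut-2-en-1-yl)magnesium chloride | CC(C)=CC[Mg]Cl | intermediate (not isolated)
3 | trimethyl(3-methylbut-2-en-1-yl)silane | CC(C)=CC[Si](C)(C)C | intermediate
4 | 2-methylcyclopent-2-en-1-one | CC1=CCCC1=O | starting material
5 | allyl bromide (3-bromoprop-1-ene) | C=CCBr | starting material
6 | trimethyl{[(3R)-2-methyl-3-(2-methylbut-3-en-2-yl)cyclopent-1-en-1-yl]oxy}silane | C[Si](C)(C)OC1=C(C)[C@@H](C(C)(C)C=C)CC1 | intermediate (not isolated)
7 | lithium (3R)-2-methyl-3-(2-methylbut-3-en-2-yl)cyclopent-1-en-1-olate | [Li]OC1=C(C)[C@@H](C(C)(C)C=C)CC1 | intermediate (not isolated)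
8 | (2R,3R)-2-allyl-2-methyl-3-(2-methylbut-3-en-2-yl)cyclopentan-1-one (allyl trans to the C3 group) | O=C1CC[C@H](C(C)(C)C=C)[C@@]1(C)CC=C | intermediate
9 | dibromomethane | BrCBr | starting material
10 | oxirane | C1CO1 | starting material
11 | dibromomethyllithium | [Li]C(Br)Br | intermediate (not isolated)
12 | lithium (1R,2R,3R)-2-allyl-1-(dibromomethyl)-2-methyl-3-(2-methylbut-3-en-2-yl)cyclopentan-1-olate (predicted major C1 epimer; C1 becomes sp2 again) | [Li]O[C@]1(C(Br)Br)CC[C@H](C(C)(C)C=C)[C@@]1(C)CC=C | intermediate (not isolated)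
13 | lithium (1R,2R,3R)-2-allyl-1-[bromo(lithio)methyl]-2-methyl-3-(2-methylbut-3-en-2-yl)cyclopentan-1-olate (β-oxido carbenoid; carbenoid carbon not configurationally defined) | [Li]O[C@]1(C([Li])Br)CC[C@H](C(C)(C)C=C)[C@@]1(C)CC=C | intermediate (not isolated)
14 | lithium (3R,4R)-3-allyl-3-methyl-4-(2-methylbut-3-en-2-yl)cyclohex-1-en-1-olate | [Li]OC1=C[C@](C)(CC=C)[C@@H](C(C)(C)C=C)CC1 | intermediate (not isolated)
15 | (2S,3R,4R)-3-allyl-2-(2-hydroxyethyl)-3-methyl-4-(2-methylbut-3-en-2-yl)cyclohexan-1-one (open form, in equilibrium with its cyclic hemiketal) | O=C1CC[C@H](C(C)(C)C=C)[C@@](C)(CC=C)[C@@H]1CCO | intermediate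
16 | (2S,3R,4R)-3-allyl-2-(2-chloroethyl)-3-methyl-4-(2-methylbut-3-en-2-yl)cyclohexan-1-one | O=C1CC[C@H](C(C)(C)C=C)[C@@](C)(CC=C)[C@@H]1CCCl | intermediate
17 | (1S,4aR,8aR)-1-(2-chloroethyl)-5,5,8a-trimethyl-3,4,4a,5,8,8a-hexahydronaphthalen-2(1H)-one | O=C1CC[C@@H]2C(C)(C)C=CC[C@@]2(C)[C@@H]1CCCl | intermediate
18 | (1S,2R,4aR,8aR)-1-(2-chloroethyl)-5,5,8a-trimethyl-2-[(trimethylsilyl)methyl]-1,2,3,4,4a,5,8,8a-octahydronaphthalen-2-ol (predicted major C2 epimer, OH cis to the angular methyl; both epimers converge) | C[Si](C)(C)C[C@@]1(O)CC[C@@H]2C(C)(C)C=CC[C@@]2(C)[C@@H]1CCCl | intermediate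
19 | (1S,2R,4aR,7R,8aR)-7-(9-borabicyclo[3.3.1]nonan-9-yl)-1-(2-chloroethyl)-5,5,8a-trimethyl-2-[(trimethylsilyl)methyl]decahydronaphthalen-2-ol | C[Si](C)(C)C[C@@]1(O)CC[C@@H]2C(C)(C)C[C@@H](B3C4CCCC3CCC4)C[C@@]2(C)[C@@H]1CCCl | intermediate (not isolated)
20 | (1S,2R,4aR,7R,8aR)-1-(2-chloroethyl)-5,5,8a-trimethyl-2-[(trimethylsilyl)methyl]decahydronaphthalene-2,7-diol | C[Si](C)(C)C[C@@]1(O)CC[C@@H]2C(C)(C)C[C@@H](O)C[C@@]2(C)[C@@H]1CCCl | intermediate
21 | dipotassium (1S,2R,4aR,7R,8aR)-1-(2-chloroethyl)-5,5,8a-trimethyl-2-[(trimethylsilyl)methyl]decahydronaphthalene-2,7-bis(olate) | C[Si](C)(C)C[C@@]1(O[K])CC[C@@H]2C(C)(C)C[C@@H](O[K])C[C@@]2(C)[C@@H]1CCCl | intermediate (not isolated)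
22 | potassium (2R,4aR,8R,8aR)-8-(2-chloroethyl)-4,4,8a-trimethyl-7-methylidenedecahydronaphthalen-2-olate | C=C1CC[C@@H]2C(C)(C)C[C@@H](O[K])C[C@@]2(C)[C@@H]1CCCl | intermediate (not isolated)
23 | (1R,4aR,7R,8aR)-1-(2-chloroethyl)-7-methoxy-5,5,8a-trimethyl-2-methylidenedecahydronaphthalene | C=C1CC[C@@H]2C(C)(C)C[C@@H](OC)C[C@@]2(C)[C@@H]1CCCl | intermediate
24 | prop-2-yn-1-ol (propargyl alcohol) | C#CCO | starting material
25 | {2-[(1R,4aR,7R,8aR)-7-methoxy-5,5,8a-trimethyl-2-methylidenedecahydronaphthalen-1-yl]ethyl}magnesium chloride | C=C1CC[C@@H]2C(C)(C)C[C@@H](OC)C[C@@]2(C)[C@@H]1CC[Mg]Cl | intermediate (not isolated)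
26 | chloromagnesium prop-2-yn-1-olate | C#CCO[Mg]Cl | intermediate (not isolated)
27 | 4-{2-[(1R,4aR,7R,8aR)-7-methoxy-5,5,8a-trimethyl-2-methylidenedecahydronaphthalen-1-yl]ethyl}-2,5-dihydro-1,2-oxamagnesole (alkenylmagnesium alkoxide chelate) | C=C1CC[C@@H]2C(C)(C)C[C@@H](OC)C[C@@]2(C)[C@@H]1CCC1=C[Mg]OC1 | intermediate (not isolated)
28 | magnesium (2Z)-5-[(1R,4aR,7R,8aR)-7-methoxy-5,5,8a-trimethyl-2-methylidenedecahydronaphthalen-1-yl]-3-(oxidomethyl)pent-2-enoate (cyclic chelate) | C=C1CC[C@@H]2C(C)(C)C[C@@H](OC)C[C@@]2(C)[C@@H]1CCC1=CC(=O)O[Mg]OC1 | intermediate (not isolated)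
29 | (2Z)-3-[(acetyloxy)methyl]-5-[(1R,4aR,7R,8aR)-7-methoxy-5,5,8a-trimethyl-2-methylidenedecahydronaphthalen-1-yl]pent-2-enoic acid | C=C1CC[C@@H]2C(C)(C)C[C@@H](OC)C[C@@]2(C)[C@@H]1CC/C(=C/C(=O)O)COC(C)=O | target

## Step count and risks

Total steps: 9. Longest linear sequence: 9 (fully linear; 4, 5, 9, 10 and 24 enter as purchased).

Steps most likely to fail:

Step 2 (the proposed new reaction). Face control by the chiral counteranion on a small α-methyl enone is unproven, and the vicinal tertiary/quaternary bond is crowded. The fallback sets out from 4 (with 3 and 5) and comes back at 8. The same Hosomi–Sakurai addition is run with the achiral acid Tf2NH (1 mol%, CH2Cl2, −78 °C), which is known chemistry, followed by the same MeLi/allyl bromide trapping. This gives the trans ketone as a racemate: 6, 7 and 8 are formed together with their mirror images, the (3S)-silyl enol ether F1, the (3S)-lithium enolate F2 and the (2S,3S)-ketone F3. Preparative supercritical-fluid chromatography on an amylose tris(3,5-dimethylphenylcarbamate) phase separates 8 from F3, so the asymmetric catalysis is replaced by a resolution.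

Step 3 (ring enlargement and hydroxyethylation). The risks are addition of LiCHBr2 to a ketone flanked by a quaternary carbon, competing migration of the C7 methylene, and sluggish C-alkylation of the hindered enolate by oxirane. The fallback sets out from 8 and comes back at 16, using a cationic halohydrin semipinacol in place of the carbenoid. Cyclopropylmagnesium bromide with CeCl3 (THF, −78 °C) gives the cyclopropyl carbinol (1S,2R,3R)-2-allyl-1-cyclopropyl-2-methyl-3-(2-methylbut-3-en-2-yl)cyclopentan-1-ol F4. Concentrated HCl (CH2Cl2, 0 °C) opens it in a Julia cyclopropylcarbinyl-to-homoallyl rearrangement to (2R,3R)-2-allyl-1-(3-chloropropylidene)-2-methyl-3-(2-methylbut-3-en-2-yl)cyclopentane F5 (E major). NBS in aqueous acetone converts the trisubstituted alkene selectively into the bromohydrin (1R,2R,3R)-2-allyl-1-(1-bromo-3-chloropropyl)-2-methyl-3-(2-methylbut-3-en-2-yl)cyclopentan-1-ol F6. AgBF4 (CH2Cl2, −20 °C) then removes the secondary bromide with 1,2-shift of the quaternary ring carbon, and K2CO3/MeOH equilibration gives 16 directly, so step 4 is not needed.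

Step 9 (one-pot carbomagnesiation, carboxylation and acetylation). The advanced Grignard reagent is the limiting partner and can be quenched by the acetylenic C–H, and the cis alkoxide may lactonise if the carboxylate is acylated first. The fallback sets out from 23 (with 24) and comes back at 29, using a copper-catalysed syn conjugate addition to an ynoate. Propargyl alcohol 24 is silylated (t-BuMe2SiCl, imidazole) to tert-butyldimethyl(prop-2-yn-1-yloxy)silane F7 and carboxylated (n-BuLi, Boc2O, THF, −78 °C) to tert-butyl 4-[(tert-butyldimethylsilyl)oxy]but-2-ynoate F8. Grignard reagent 25 made from 23 adds to F8 (CuBr·SMe2 10 mol%, Me3SiCl, THF, −78 °C) in a syn fashion to give the (2Z) silyl ether tert-butyl ester F9. Bu4NF buffered with AcOH (THF, 0 °C) gives the (2Z) hydroxy tert-butyl ester F10, which is acetylated at once (Ac2O, pyridine, 0 °C) to the (2Z) acetoxy tert-butyl ester F11. Me3SiOTf with 2,6-lutidine (CH2Cl2, 0 °C; then H2O) cleaves the tert-butyl ester without protic acid to give 29.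

## Further compounds

F1 | step 2 | trimethyl{[(3S)-2-methyl-3-(2-methylbut-3-en-2-yl)cyclopent-1-en-1-yl]oxy}silane | C[Si](C)(C)OC1=C(C)[C@H](C(C)(C)C=C)CC1
F2 | step 2 | lithium (3S)-2-methyl-3-(2-methylbut-3-en-2-yl)cyclopent-1-en-1-olate | [Li]OC1=C(C)[C@H](C(C)(C)C=C)CC1
F3 | step 2 | (2S,3S)-2-allyl-2-methyl-3-(2-methylbut-3-en-2-yl)cyclopentan-1-one | O=C1CC[C@@H](C(C)(C)C=C)[C@]1(C)CC=C
F4 | step 3 | (1S,2R,3R)-2-allyl-1-cyclopropyl-2-methyl-3-(2-methylbut-3-en-2-yl)cyclopentan-1-ol | O[C@]1(C2CC2)CC[C@H](C(C)(C)C=C)[C@@]1(C)CC=C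
F5 | step 3 | (1E,2R,3R)-2-allyl-1-(3-chloropropylidene)-2-methyl-3-(2-methylbut-3-en-2-yl)cyclopentane (E drawn, minor Z isomer converges) | ClCC/C=C1\CC[C@H](C(C)(C)C=C)[C@@]1(C)CC=C
F6 | step 3 | (1R,2R,3R)-2-allyl-1-(1-bromo-3-chloropropyl)-2-methyl-3-(2-methylbut-3-en-2-yl)cyclopentan-1-ol (epimers at the bromide carbon, both converge) | O[C@]1(C(Br)CCCl)CC[C@H](C(C)(C)C=C)[C@@]1(C)CC=C
F7 | step 9 | tert-butyldimethyl(prop-2-yn-1-yloxy)silane | C#CCO[Si](C)(C)C(C)(C)C
F8 | step 9 | tert-butyl 4-[(tert-butyldimethylsilyl)oxy]but-2-ynoate | CC(C)(C)OC(=O)C#CCO[Si](C)(C)C(C)(C)C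
F9 | step 9 | tert-butyl (2Z)-3-{[(tert-butyldimethylsilyl)oxy]methyl}-5-[(1R,4aR,7R,8aR)-7-methoxy-5,5,8a-trimethyl-2-methylidenedecahydronaphthalen-1-yl]pent-2-enoate | C=C1CC[C@@H]2C(C)(C)C[C@@H](OC)C[C@@]2(C)[C@@H]1CC/C(=C/C(=O)OC(C)(C)C)CO[Si](C)(C)C(C)(C)C
F10 | step 9 | tert-butyl (2Z)-3-(hydroxymethyl)-5-[(1R,4aR,7R,8aR)-7-methoxy-5,5,8a-trimethyl-2-methylidenedecahydronaphthalen-1-yl]pent-2-enoate | C=C1CC[C@@H]2C(C)(C)C[C@@H](OC)C[C@@]2(C)[C@@H]1CC/C(=C/C(=O)OC(C)(C)C)CO
F11 | step 9 | tert-butyl (2Z)-3-[(acetyloxy)methyl]-5-[(1R,4aR,7R,8aR)-7-methoxy-5,5,8a-trimethyl-2-methylidenedecahydronaphthalen-1-yl]pent-2-enoate | C=C1CC[C@@H]2C(C)(C)C[C@@H](OC)C[C@@]2(C)[C@@H]1CC/C(=C/C(=O)OC(C)(C)C)COC(C)=O
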